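**Plan**

- Retrosynthesis: cut first the CH2–C(=O) bond of the dihydrochalcone chain (addition of the formyl C–H of 2,4-dihydroxybenzaldehyde across a 6-vinylchromene), then the vinyl C=C (Wittig), then the C7–prenyl bond (aromatic Claisen), then the pyran ring bonds C4–C4a and O1–C2 (propargyl Claisen cascade), back to 3,4-dihydroxybenzaldehyde.
- Forward: ring B is bought as 3,4-dihydroxybenzaldehyde. Its para hydroxyl is O-alkylated with 3-chloro-3-methylbut-1-yne and heated to fuse the 2,2-dimethyl-2H-pyran ring. The remaining hydroxyl receives the same C5 unit, which is semi-hydrogenated and rearranged to place the prenyl group on C7. The aldehyde becomes the vinyl group, and ring A is joined last.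
- Enabling feature: the C2 hydroxyl of ring A lies ortho to the ketone carbon, so the ketone can come from a salicylaldehyde whose phenoxide holds rhodium in a five-membered chelate (Rh, acyl C, C1, C2, O). This turns the formyl carbon into an acyl donor (polarity reversal) that adds to the unpolarised vinyl group on C6 of the chromene, with no protecting group or leaving group.
- Stereochemistry: none to set. The target has no stereocentre and no configurable alkene; the selectivity questions are regiochemical only.

Key step: step 7

Remark: compounds 1, 2 and 12 are taken as commercial; the transient dienone 9 is racemic and its stereocentre is lost on tautomerisation.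

**Route**

Step 1
Reactants: 1 3,4-dihydroxybenzaldehyde; 2 3-chloro-3-methylbut-1-yne
Product: 3 3-hydroxy-4-[(2-methylbut-3-yn-2-yl)oxy]benzaldehyde
Conditions: 2 (1.1 equiv), DBU (1.05 equiv), CuCl2·2H2O (1 mol%), MeCN, 0 °C, argon
Reagents that add atoms: none
Why: Copper-catalysed propargylic etherification (O-alkylation through a copper acetylide/allenylidene) should occur at the C4 hydroxyl alone, because with one equivalent of base only this more acidic phenol, para to the formyl group, is ionised.

Step 2
Reactants: 3 3-hydroxy-4-[(2-methylbut-3-yn-2-yl)oxy]benzaldehyde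
Product: 6 8-hydroxy-2,2-dimethyl-2H-chromene-6-carbaldehyde, via ortho-allenylphenol 4 (not isolated), via ortho-quinone methide 5 (not isolated)
Conditions: N,N-diethylaniline, 190 °C, argon
Reagents that add atoms: none
Why: A thermal propargyl Claisen rearrangement ([3,3]) to C5, the only free ortho position, followed by tautomerisation to 4, a 1,5-hydrogen shift to 5 and an oxa-6π electrocyclisation should close the 2,2-dimethyl-2H-pyran ring, as is usual for aryl 1,1-dimethylpropargyl ethers.

Step 3
Reactants: 6 8-hydroxy-2,2-dimethyl-2H-chromene-6-carbaldehyde; 2 3-chloro-3-methylbut-1-yne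
Product: 7 2,2-dimethyl-8-[(2-methylbut-3-yn-2-yl)oxy]-2H-chromene-6-carbaldehyde
Conditions: 2 (1.3 equiv), DBU (1.3 equiv), CuCl2·2H2O (1 mol%), MeCN, 0 °C to rt
Reagents that add atoms: none
Why: The same copper-catalysed propargylic O-alkylation should etherify the single remaining phenol at C8, the tertiary chloride reacting through an allenylidene-type electrophile so that steric hindrance is no obstacle.

Step 4
Reactants: 7 2,2-dimethyl-8-[(2-methylbut-3-yn-2-yl)oxy]-2H-chromene-6-carbaldehyde
Product: 8 2,2-dimethyl-8-[(2-methylbut-3-en-2-yl)oxy]-2H-chromene-6-carbaldehyde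
Conditions: H2 (1 atm), Pd on CaCO3 poisoned with Pb(OAc)2 (Lindlar catalyst), quinoline, EtOAc, rt, stopped at one equivalent of H2
Reagents that add atoms: none
Why: Lindlar semi-hydrogenation should stop at the terminal alkene because the poisoned palladium surface binds the alkyne far more strongly than the product alkene, the ring C3=C4 alkene or the aldehyde.

Step 5
Reactants: 8 2,2-dimethyl-8-[(2-methylbut-3-en-2-yl)oxy]-2H-chromene-6-carbaldehyde
Product: 10 8-hydroxy-2,2-dimethyl-7-(3-methylbut-2-en-1-yl)-2H-chromene-6-carbaldehyde, via cyclohexadienone 9 (not isolated)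
Conditions: N,N-diethylaniline, 140 °C, argon
Reagents that add atoms: none
Why: The aromatic Claisen rearrangement ([3,3]) of the aryl 1,1-dimethylallyl ether should deliver the allyl unit with transposition to C7, the only ortho position bearing hydrogen (C8a is blocked), and tautomerisation of dienone 9 then gives the ortho-prenylphenol.

Step 6
Reactants: 10 8-hydroxy-2,2-dimethyl-7-(3-methylbut-2-en-1-yl)-2H-chromene-6-carbaldehyde
Product: 11 6-ethenyl-2,2-dimethyl-7-(3-methylbut-2-en-1-yl)-2H-chromen-8-ol
Conditions: MePPh3Br (2.6 equiv), KOtBu (2.5 equiv), THF, 0 °C to rt; aq. NH4Cl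
Reagents that add atoms: methyltriphenylphosphonium bromide, C[P+](c1ccccc1)(c1ccccc1)c1ccccc1.[Br-]
Why: Wittig methylenation with an excess of ylide should convert the aldehyde into the vinyl group, the phenol being carried through as its phenoxide, which sits meta to the formyl group and so does not deactivate it.

Step 7
Reactants: 11 6-ethenyl-2,2-dimethyl-7-(3-methylbut-2-en-1-yl)-2H-chromen-8-ol; 12 2,4-dihydroxybenzaldehyde
Product: 13 1-(2,4-dihydroxyphenyl)-3-[8-hydroxy-2,2-dimethyl-7-(3-methylbut-2-en-1-yl)-2H-chromen-6-yl]propan-1-one
Conditions: 12 (1.5 equiv), [Rh(cod)Cl]2 (2.5 mol%), BINOL-derived phosphoramidite ligand (10 mol%), K3PO4 (10 mol%), 1,2-dichloroethane, 70 °C, argon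
Reagents that add atoms: none
Why: K3PO4 generates the C2 phenoxide of 12, which binds monovalent rhodium so that oxidative addition of the formyl C–H gives a five-membered acyl(hydrido)rhodium phenoxide chelate of trivalent rhodium; the vinyl group of 11 then inserts into Rh–H with the metal at the terminal carbon, and C–C reductive elimination forms the CH2–C(=O) bond and returns monovalent rhodium. The closest known reaction type is the chelation-assisted, rhodium/phosphoramidite-catalysed intermolecular hydroacylation of terminal alkenes with salicylaldehydes, which is linear-selective. No ring is closed and no stereocentre is formed. The step needs linear regioselectivity, which should follow because benzylic (branched) insertion is reversible while reductive elimination from that secondary alkyl is slowed by the bulky ligand and by the prenyl group on C7 next to the vinyl group. It also needs site selectivity among three alkenes, secured because only the monosubstituted vinyl group can coordinate and insert, the trisubstituted prenyl alkene and the C3=C4 alkene beside the quaternary C2 being too hindered. Decarbonylation is held back by the chelate, and the other phenols cannot chelate the acyl carbon and so should be spectators.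

**Compound list**

1 | 3,4-dihydroxybenzaldehyde | O=Cc1ccc(O)c(O)c1 | starting material
2 | 3-chloro-3-methylbut-1-yne | CC(C)(Cl)C#C | starting material
3 | 3-hydroxy-4-[(2-methylbut-3-yn-2-yl)oxy]benzaldehyde | O=Cc1ccc(OC(C)(C)C#C)c(O)c1 | intermediate
4 | ortho-allenylphenol: 3,4-dihydroxy-5-(3-methylbuta-1,2-dien-1-yl)benzaldehyde | O=Cc1cc(O)c(O)c(C=C=C(C)C)c1 | intermediate
5 | ortho-quinone methide: 5-hydroxy-3-(3-methylbut-2-en-1-ylidene)-4-oxocyclohexa-1,5-diene-1-carbaldehyde | O=CC1=CC(=CC=C(C)C)C(=O)C(O)=C1 | intermediate
6 | 8-hydroxy-2,2-dimethyl-2H-chromene-6-carbaldehyde | O=Cc1cc(O)c2OC(C)(C)C=Cc2c1 | intermediate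
7 | 2,2-dimethyl-8-[(2-methylbut-3-yn-2-yl)oxy]-2H-chromene-6-carbaldehyde | O=Cc1cc(OC(C)(C)C#C)c2OC(C)(C)C=Cc2c1 | intermediate
8 | 2,2-dimethyl-8-[(2-methylbut-3-en-2-yl)oxy]-2H-chromene-6-carbaldehyde | O=Cc1cc(OC(C)(C)C=C)c2OC(C)(C)C=Cc2c1 | intermediate
9 | cyclohexadienone: 2,2-dimethyl-7-(3-methylbut-2-en-1-yl)-8-oxo-7,8-dihydro-2H-chromene-6-carbaldehyde (racemic, transient) | O=CC1=CC2=C(OC(C)(C)C=C2)C(=O)C1CC=C(C)C | intermediate
10 | 8-hydroxy-2,2-dimethyl-7-(3-methylbut-2-en-1-yl)-2H-chromene-6-carbaldehyde | O=Cc1cc2C=CC(C)(C)Oc2c(O)c1CC=C(C)C | intermediate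
11 | 6-ethenyl-2,2-dimethyl-7-(3-methylbut-2-en-1-yl)-2H-chromen-8-ol | C=Cc1cc2C=CC(C)(C)Oc2c(O)c1CC=C(C)C | intermediate
12 | 2,4-dihydroxybenzaldehyde | O=Cc1ccc(O)cc1O | starting material
13 | 1-(2,4-dihydroxyphenyl)-3-[8-hydroxy-2,2-dimethyl-7-(3-methylbut-2-en-1-yl)-2H-chromen-6-yl]propan-1-one | CC(C)=CCc1c(CCC(=O)c2ccc(O)cc2O)cc2c(c1O)OC(C)(C)C=C2 | target

**Summary**

Total step count: 7. Longest linear sequence: 7 steps (1 to 13).

**Steps most likely to fail**

For step 7, the risks are erosion of linear regioselectivity through reductive elimination from the benzylic rhodium alkyl, and catalyst death by decarbonylation or by binding of the non-chelating phenoxides. The fallback sets out from aldehyde 10 and changes the bond construction to an aldol route. A Claisen–Schmidt condensation of 10 with commercial 2',4'-dihydroxyacetophenone (50% aq. KOH, EtOH, rt) should give the chalcone (E)-1-(2,4-dihydroxyphenyl)-3-[8-hydroxy-2,2-dimethyl-7-(3-methylbut-2-en-1-yl)-2H-chromen-6-yl]prop-2-en-1-one F1. Conjugate reduction of the enone with [CuH(PPh3)]6 in wet THF should then leave the chromene and prenyl alkenes untouched; an excess is used because the phenols consume hydride and serve as the proton source. The fallback comes back to the route at 13.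

For step 1, the risks are loss of site selectivity between the two catechol hydroxyls, double alkylation, and copper-mediated oxidation of the free catechol. The fallback sets out from 1 and differentiates the hydroxyls by protection.
- The dianion of 1 (NaH, 2.2 equiv, DMSO) should react with MOMCl (1.0 equiv) at the more nucleophilic C3 oxide to give 4-hydroxy-3-(methoxymethoxy)benzaldehyde F2.
- The one remaining phenol is alkylated with 2 (DBU, CuCl2·2H2O cat., MeCN) to give 3-(methoxymethoxy)-4-[(2-methylbut-3-yn-2-yl)oxy]benzaldehyde F3.
- Heating in N,N-diethylaniline at 190 °C should give 8-(methoxymethoxy)-2,2-dimethyl-2H-chromene-6-carbaldehyde F4.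
- Cleavage of the acetal (2 M HCl, MeOH, 40 °C, before any prenyl group is present) returns to the route at 6.

For step 5, the risks are fragmentation of the tertiary allyl aryl ether with loss of isoprene, and migration of the allyl unit to the para position C5 by way of the blocked ortho position C8a. The fallback sets out from 6 and builds the prenyl group in two stages.
- O-allylation (allyl bromide, K2CO3, acetone, reflux) gives 2,2-dimethyl-8-(prop-2-en-1-yloxy)-2H-chromene-6-carbaldehyde F5.
- The Claisen rearrangement of this primary allyl ether (N,N-diethylaniline, 190 °C) should give 8-hydroxy-2,2-dimethyl-7-(prop-2-en-1-yl)-2H-chromene-6-carbaldehyde F6.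
- Cross-metathesis with excess 2-methylbut-2-ene (second-generation Grubbs catalyst, CH2Cl2, 40 °C) should convert the terminal allyl group into the prenyl group, returning to the route at 10.

**Further compounds**

F1 | step 7 | (E)-1-(2,4-dihydroxyphenyl)-3-[8-hydroxy-2,2-dimethyl-7-(3-methylbut-2-en-1-yl)-2H-chromen-6-yl]prop-2-en-1-one | CC(C)=CCc1c(/C=C/C(=O)c2ccc(O)cc2O)cc2c(c1O)OC(C)(C)C=C2
F2 | step 1 | 4-hydroxy-3-(methoxymethoxy)benzaldehyde | COCOc1cc(C=O)ccc1O
F3 | step 1 | 3-(methoxymethoxy)-4-[(2-methylbut-3-yn-2-yl)oxy]benzaldehyde | COCOc1cc(C=O)ccc1OC(C)(C)C#C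
F4 | step 1 | 8-(methoxymethoxy)-2,2-dimethyl-2H-chromene-6-carbaldehyde | COCOc1cc(C=O)cc2C=CC(C)(C)Oc12
F5 | step 5 | 2,2-dimethyl-8-(prop-2-en-1-yloxy)-2H-chromene-6-carbaldehyde | C=CCOc1cc(C=O)cc2C=CC(C)(C)Oc12
F6 | step 5 | 8-hydroxy-2,2-dimethyl-7-(prop-2-en-1-yl)-2H-chromene-6-carbaldehyde | C=CCc1c(C=O)cc2C=CC(C)(C)Oc2c1O
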